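(The readings are calculated from invented constants; noise was put on by code.)

**Amounts.** In both earlier runs the target column already holds the idle adduct, so it is the asked total. You see a lag (induction period): the south-east total still reads 0% at 4.00 h.

in all of them: gas phase 200 mM (held)

|  | solid substrate | catalyst | remark | time |
|---|---|---|---|---|
| west | 2 M | 1.8 mol% | run made earlier |  |
| south-east | 2 M | 7 mol% | run made earlier |  |
| flask | 2.0 M | 3.5 mol% |  | 30 h |

| run | time / h | target / % | idle adduct / % |
|---|---|---|---|
| west | 2.00 | 0 | 0.6 |
| west | 3.00 | 0 | 0.8 |
| west | 4.00 | 0 | 1.2 |
| west | 6.00 | 1.3 | 0.7 |
| west | 10.0 | 0.1 | 0 |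
| west | 15.0 | 3.1 | 1.9 |
| west | 25.0 | 5.2 | 4.7 |
| south-east | 1.33 | 0 | 0.5 |
| south-east | 4.00 | 0 | 0.4 |
| south-east | 6.00 | 1.8 | 1.3 |
| south-east | 10.0 | 4.6 | 2.0 |
| south-east | 15.0 | 7.1 | 4.4 |
| south-east | 20.0 | 10.0 | 7.7 |
| south-east | 25.0 | 15.5 | 13.3 |

(scatter of a reading: 1 percentage point)

- for target the idle adduct is counted in
- as a solid, counted per litre of solution: solid substrate
- the analysis behind the earlier runs scatters by 1 percentage point, standard deviation
- at the start none of the gas phase is in solution
- at the start none of the solid substrate is in solution

- the target and idle adduct together standing at 30 h, as a percentage of the solid substrate charged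
- the change that raises the amount of target and idle adduct together at 30 h, in percent of the solid substrate charged most ("none" if none brings more than 2 percentage points) (zeta / gamma / eta / beta / none)
- amount of target and idle adduct together at 30 h, in percent of the solid substrate charged, after beta

- zeta: doubling the amount of catalyst, all else as stated
- gamma: doubling the saturation concentration of gas phase, all else as stated
- eta: doubling the solubility of the solid substrate, all else as stated
- beta: doubling the transfer coefficient of the gas phase, all else as stated

**Zero of scale.** A rate steady from time zero makes the total grow in step with time, so steady means an exponent of 1. The south-east total goes from 7.1% at 15.0 h to 15.5% at 25.0 h. That gives 1.53 as the time exponent: the logarithm of the total's growth over the logarithm of the time's growth. It is a reading, with the scatter in it. It stands above the steady value, so over this stretch the south-east total grows faster than time does; the lag may account for part of that.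

**Catalyst step.** At 25.0 h, the south-east total is 2.98 times the west total, for 3.89 times the loading. The catalyst exponent is therefore 0.804, below proportional.

**My reckoning.** Scaling the west total to 3.5 mol% gives 8.88%. The time exponent carries that from 25.0 h to 30 h, which gives 11.7% for the flask. These two exponents do not separate gas from solid as the slow feed. My judgement is the solid, so I pick eta and expect beta to add little.

**The forecast.** Reading “then a straight line”, it gives 11.5%, gamma as best, and 13.5% after beta.

**The result.** The flask gives 11.7%. The best change is eta, worth 11 percentage points, while beta adds 0.24 points, for 12.0%. In the flask at 15.0 h, starting material stands at 47.7% of saturation and dissolved gas at 95.4%, lower for the starting material. Run the time exponent back from 11.7% to 15.0 h: it gives 4.05%, and the flask held 4.03%.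

    gas phase ⇌ dissolved gas, rate k1*(csat - [dissolved gas]) (kL = 1.80 h⁻¹)
    starting material + dissolved gas + catalyst → catalyst + target (k = 2.10 L² mol⁻² h⁻¹)
    dissolved gas + target ⇌ idle adduct, settled at all times (K = 44.0 L mol⁻¹)
    solid substrate ⇌ starting material, rate k4*(cs4 - [starting material]) while solid is left; crystals form when [starting material] > cs4 (solubility = 0.660 M, k = 0.0560 h⁻¹)

**Second flask.** For the same flask read at 8.0 h, the time exponent gives 1.55%. The computed total is 1.36%, a little lower.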